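**Plan**

1. Cuts: C7'=C8' (Julia–Kocienski) and C7=C8 (Wittig) divide the C40 skeleton into crocetindial (C20) and two C10 end groups, each already carrying its own ester. In the ε-end the ring bond C1'–C6' is cut, then C6'=C7', C5'–C6' and C2'–C3'; in the β-end C6–C7 is cut.
2. Enabling feature: in the ε-ring (C1'–C6') the quaternary gem-dimethyl carbon C1' is bonded to the stereogenic, doubly allylic C6', which carries the chain carbon C7'. C1' can therefore be a tertiary radical made from an isopropenyl group, and C6' the β-carbon of a C6'=C7' acceptor whose sulfone on C7' later serves the chain olefination.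
3. Forward order: sulfonyl phosphonate (steps 1–2); acyclic ε-precursor (steps 3–7); ε-ring closed in step 8, the only ring made (the β-ring is bought as actinol); β-end C10 ylide joined to crocetindial (steps 9–14); the halves joined at C7'=C8' and equilibrated to all-E (step 15).
4. Stereochemistry: C3' from reagent-controlled asymmetric methallylboration; C6' by 1,4-induction from C3' in the ring closure; C3 from (4R,6R)-actinol; (Z)-C4'=C5' from hydroxyl-directed trans-hydroalumination; chain E-alkenes from the olefinations and the final iodine equilibration.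

Key step: step 8

Assumption: (4R,6R)-actinol, crocetin dialdehyde, but-2-ynal, 2-methylallylmagnesium chloride, (+)-B-methoxydiisopinocampheylborane and diethyl (iodomethyl)phosphonate are taken as purchasable; carotenoid numbering (primed locants for the ε-half) is used for fragments, and compound 26 stands for the Z-part of the crude olefination mixture.

**Route**

Step 1
Reactants: 1 1-phenyl-1H-tetrazole-5-thiol; 2 diethyl (iodomethyl)phosphonate
Product: 3 diethyl {[(1-phenyl-1H-tetrazol-5-yl)sulfanyl]methyl}phosphonate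
Conditions: K2CO3, DMF, 60 °C
Reagents that add atoms: none
Why: SN2 S-alkylation of the soft tetrazolethiolate at the iodomethyl carbon, sulfur reacting in preference to ring nitrogen under carbonate conditions.

Step 2
Reactants: 3 diethyl {[(1-phenyl-1H-tetrazol-5-yl)sulfanyl]methyl}phosphonate
Product: 4 diethyl {[(1-phenyl-1H-tetrazol-5-yl)sulfonyl]methyl}phosphonate
Conditions: mCPBA (3 equiv), CH2Cl2, 0 °C → reflux
Reagents that add atoms: 3-chloroperbenzoic acid, O=C(OO)c1cccc(Cl)c1
Why: Peracid oxidation of the sulfide through the sulfoxide to the sulfone, in a molecule that holds no other oxidisable group.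

Step 3
Reactants: 5 but-2-ynal; 6 2-methylallylmagnesium chloride
Product: 8 (4R)-2-methylhept-1-en-5-yn-4-ol, via borinate ester 7 (not isolated)
Conditions: (+)-Ipc2BOMe [from (−)-α-pinene], 6, Et2O, 0 °C → rt; 5, −78 °C; then NaOH, H2O2, 0 °C → rt
Reagents that add atoms: none
Why: Asymmetric allylboration: the methallylborane formed in the flask adds to the aldehyde through a six-membered chair transition state whose facial bias comes from the isopinocampheyl groups, and the reagent from (−)-α-pinene should give the (R)-propargylic alcohol that becomes C3'.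

Step 4
Reactants: 8 (4R)-2-methylhept-1-en-5-yn-4-ol
Product: 10 (4R,5Z)-6-iodo-2-methylhepta-1,5-dien-4-ol, via alkenylalanate 9 (not isolated)
Conditions: sodium bis(2-methoxyethoxy)aluminium hydride (1.3 equiv), THF, 0 °C → rt; then I2, THF, −78 °C → 0 °C
Reagents that add atoms: iodine, II
Why: Hydroxyl-directed trans-hydroalumination of the propargylic alcohol places aluminium on the distal alkyne carbon in a five-membered alkoxyalanate, and iodinolysis with retention gives the (Z)-iodoalkene that fixes the later C4'=C5' geometry.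

Step 5
Reactants: 10 (4R,5Z)-6-iodo-2-methylhepta-1,5-dien-4-ol; 11 tetradecanoyl chloride
Product: 12 (4R,5Z)-6-iodo-2-methylhepta-1,5-dien-4-yl tetradecanoate
Conditions: pyridine, DMAP (cat.), CH2Cl2, 0 °C → rt
Reagents that add atoms: none
Why: DMAP-catalysed acylation of the secondary allylic alcohol installs the final C3' ester before any electrophilic alkene exists, and no bond to the stereocentre is broken.

Step 6
Reactants: 12 (4R,5Z)-6-iodo-2-methylhepta-1,5-dien-4-yl tetradecanoate
Product: 13 (2Z,4R)-2,6-dimethyl-1-oxohepta-2,6-dien-4-yl tetradecanoate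
Conditions: Pd(PPh3)4 (5 mol %), CO (3 bar), Bu3SnH (slow addition), THF, 50 °C
Reagents that add atoms: carbon monoxide, [C-]#[O+]
Why: Palladium-catalysed reductive carbonylation (formylation with CO and tin hydride): oxidative addition into C–I with retention, CO insertion and hydride transfer give the (Z)-enal (C6' as the formyl carbon) under neutral conditions that an ester tolerates.

Step 7
Reactants: 13 (2Z,4R)-2,6-dimethyl-1-oxohepta-2,6-dien-4-yl tetradecanoate; 4 diethyl {[(1-phenyl-1H-tetrazol-5-yl)sulfonyl]methyl}phosphonate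
Product: 14 (1E,3Z,5R)-3,7-dimethyl-1-[(1-phenyl-1H-tetrazol-5-yl)sulfonyl]octa-1,3,7-trien-5-yl tetradecanoate
Conditions: LiCl, i-Pr2NEt, MeCN, 0 °C → rt
Reagents that add atoms: none
Why: Horner–Wadsworth–Emmons olefination under mild lithium chloride/amine conditions, which spare the ester and the (Z)-enal; the sulfonyl-stabilised phosphonate should give the (E)-vinyl sulfone.

Step 8
Reactants: 14 (1E,3Z,5R)-3,7-dimethyl-1-[(1-phenyl-1H-tetrazol-5-yl)sulfonyl]octa-1,3,7-trien-5-yl tetradecanoate
Product: 15 (1R,4R)-3,5,5-trimethyl-4-{[(1-phenyl-1H-tetrazol-5-yl)sulfonyl]methyl}cyclohex-2-en-1-yl tetradecanoate (ester and sulfonylmethyl arm trans; 3'R,6'R in carotenoid numbering)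
Conditions: Fe(acac)3 (0.3 equiv), PhSiH3 (2.5 equiv), EtOH/THF/(CH2OH)2, 0.01 M, 60 °C
Reagents that add atoms: none
Why: An iron(III) hydride formed from Fe(acac)3 and phenylsilane should transfer a hydrogen atom to the CH2 terminus of the isopropenyl group, which creates the second methyl group and the tertiary C1' radical; this nucleophilic radical adds to C6', the β-carbon of the sulfonyl-activated alkene, and the α-sulfonyl radical left on C7' is reduced by iron(II) and protonated by ethanol. The closest known reaction type is the iron-hydride reductive coupling of donor alkenes with vinyl sulfones and enones (a hydrogen-atom-transfer Giese addition), including ring closures that build quaternary carbons. The ε-ring closes in a 6-exo-trig mode, helped by the (Z)-C4'=C5' bond, which holds C3' and C6' on the same side and pre-folds the chain. C6' is the only new stereocentre and is set by 1,4-induction from C3': in the half-chair transition state the myristate should sit pseudo-equatorial, because a pseudo-axial ester would clash 1,3 with the methyl group of the radical carbon on the same face, and the sulfonylvinyl arm should turn outward in an s-trans-like rotamer that keeps part of the diene conjugation, which places C7' trans to the ester. The step needs hydrogen-atom transfer to the electron-rich 1,1-disubstituted alkene rather than to the electron-poor diene or the trisubstituted ring alkene of the product, which the polarity preference of the metal hydride should secure, and it needs the ring alkene to stay at C4'=C5', which the neutral conditions secure while also sparing the allylic ester and the tetrazolyl sulfone.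

Step 9
Reactants: 16 (4R,6R)-4-hydroxy-2,2,6-trimethylcyclohexan-1-one (actinol); 17 hexadecanoyl chloride
Product: 18 (1R,5R)-3,3,5-trimethyl-4-oxocyclohexyl hexadecanoate
Conditions: pyridine, DMAP (cat.), CH2Cl2, 0 °C → rt
Reagents that add atoms: none
Why: DMAP-catalysed acylation of the secondary alcohol installs the C3 palmitate on the chiral-pool ketone without touching the carbinol configuration.

Step 10
Reactants: 18 (1R,5R)-3,3,5-trimethyl-4-oxocyclohexyl hexadecanoate
Product: 19 (1R)-3,5,5-trimethyl-4-{[(trifluoromethyl)sulfonyl]oxy}cyclohex-3-en-1-yl hexadecanoate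
Conditions: Tf2O, 2,6-di-tert-butyl-4-methylpyridine, CH2Cl2, 0 °C → rt
Reagents that add atoms: trifluoromethanesulfonic anhydride, O=S(=O)(OS(=O)(=O)C(F)(F)F)C(F)(F)F
Why: Enol triflate formation with triflic anhydride and a hindered pyridine base, conditions that tolerate the ester; the quaternary α-carbon leaves only one enolisable proton, so only the future C5=C6 alkene can form, and the methyl-bearing stereocentre is removed on purpose.

Step 11
Reactants: 19 (1R)-3,5,5-trimethyl-4-{[(trifluoromethyl)sulfonyl]oxy}cyclohex-3-en-1-yl hexadecanoate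
Product: 20 (1R)-4-formyl-3,5,5-trimethylcyclohex-3-en-1-yl hexadecanoate
Conditions: Pd(PPh3)4 (5 mol %), LiCl, CO (3 bar), Bu3SnH (slow addition), THF, 50 °C
Reagents that add atoms: carbon monoxide, [C-]#[O+]
Why: Palladium-catalysed reductive carbonylation of the vinyl triflate (chloride assisting the triflate-derived palladium species) brings in C7 as the aldehyde of a 3-acyloxy-β-cyclocitral.

Step 12
Reactants: 20 (1R)-4-formyl-3,5,5-trimethylcyclohex-3-en-1-yl hexadecanoate
Product: 21 (1R)-4-(hydroxymethyl)-3,5,5-trimethylcyclohex-3-en-1-yl hexadecanoate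
Conditions: NaBH4, CeCl3·7H2O, MeOH/THF, −20 °C
Reagents that add atoms: none
Why: Luche reduction: cerium-assisted 1,2-reduction of the hindered enal by borohydride at low temperature, where the long-chain ester is not reduced.

Step 13
Reactants: 21 (1R)-4-(hydroxymethyl)-3,5,5-trimethylcyclohex-3-en-1-yl hexadecanoate
Product: 22 {[(4R)-4-(hexadecanoyloxy)-2,6,6-trimethylcyclohex-1-en-1-yl]methyl}triphenylphosphonium bromide
Conditions: PPh3·HBr, CH2Cl2/MeOH, rt
Reagents that add atoms: triphenylphosphine hydrobromide, [Br-].c1ccc(cc1)[PH+](c1ccccc1)c1ccccc1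
Why: Conversion of the allylic alcohol into the phosphonium salt through the allyl cation, which the phosphine captures at the primary terminus, the standard entry to cyclogeranyl-type Wittig salts.

Step 14
Reactants: 22 {[(4R)-4-(hexadecanoyloxy)-2,6,6-trimethylcyclohex-1-en-1-yl]methyl}triphenylphosphonium bromide; 23 crocetindial
Product: 25 all-E (3R)-3-(hexadecanoyloxy)-8'-apo-β-caroten-8'-al, via phosphonium ylide 24 (not isolated)
Conditions: NaHMDS (1.0 equiv), THF, −78 → 0 °C; then added to 23 (3 equiv), CH2Cl2/THF, −78 °C → rt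
Reagents that add atoms: none
Why: Wittig olefination of the allylic ylide with one formyl group of the dialdehyde used in excess forms C7=C8; steric compression next to the ring should favour the E alkene, and the mono-adduct is separated from recovered dialdehyde.

Step 15
Reactants: 15 (1R,4R)-3,5,5-trimethyl-4-{[(1-phenyl-1H-tetrazol-5-yl)sulfonyl]methyl}cyclohex-2-en-1-yl tetradecanoate; 25 all-E (3R)-3-(hexadecanoyloxy)-8'-apo-β-caroten-8'-al
Product: 27 (3R,3'R,6'R)-β,ε-carotene-3,3'-diol 3-hexadecanoate 3'-tetradecanoate (all-E target), via 7'Z-isomer 26 (not isolated)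
Conditions: KHMDS (1.1 equiv) added to 15 + 25, THF, −78 °C → rt; NH4Cl work-up; crude polyene: I2 (2 mol %), CH2Cl2/hexane, daylight, N2, rt
Reagents that add atoms: none
Why: Julia–Kocienski olefination: the metalated tetrazolyl sulfone adds to the aldehyde and the alkoxide undergoes Smiles rearrangement with loss of sulfur dioxide and the tetrazolone to form C7'=C8', after which iodine-catalysed equilibration should relax the hindered 7'Z part to the all-E polyene without touching the three stereocentres.

**Compound list**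

1 | 1-phenyl-1H-tetrazole-5-thiol | SC1=NN=NN1c1ccccc1 | starting material
2 | diethyl (iodomethyl)phosphonate | CCOP(=O)(CI)OCC | starting material
3 | diethyl {[(1-phenyl-1H-tetrazol-5-yl)sulfanyl]methyl}phosphonate | CCOP(=O)(CSC1=NN=NN1c1ccccc1)OCC | intermediate
4 | diethyl {[(1-phenyl-1H-tetrazol-5-yl)sulfonyl]methyl}phosphonate | CCOP(=O)(CS(=O)(=O)C1=NN=NN1c1ccccc1)OCC | intermediate
5 | but-2-ynal | CC#CC=O | starting material
6 | 2-methylallylmagnesium chloride | C=C(C)C[Mg]Cl | starting material
7 | (4R)-2-methylhept-1-en-5-yn-4-yl diisopinocampheylborinate (isopinocampheyl groups from (−)-α-pinene) | C=C(C)C[C@@H](OB([C@H]1C[C@H]2C[C@H](C2(C)C)[C@@H]1C)[C@H]1C[C@H]2C[C@H](C2(C)C)[C@@H]1C)C#CC | intermediate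
8 | (4R)-2-methylhept-1-en-5-yn-4-ol | C=C(C)C[C@@H](O)C#CC | intermediate
9 | sodium cyclic alkoxy(alkenyl)bis(2-methoxyethoxy)alanate (five-membered O–Al–C(CH3)=CH–CH ring, Al on the methyl-bearing alkene carbon, cis to the carbinol carbon) | [Na+].C=C(C)C[C@@H]1C=C(C)[Al-](OCCOC)(OCCOC)O1 | intermediate
10 | (4R,5Z)-6-iodo-2-methylhepta-1,5-dien-4-ol | C=C(C)C[C@@H](O)/C=C(C)\I | intermediate
11 | tetradecanoyl chloride (myristoyl chloride) | CCCCCCCCCCCCCC(=O)Cl | starting material
12 | (4R,5Z)-6-iodo-2-methylhepta-1,5-dien-4-yl tetradecanoate | C=C(C)C[C@@H](OC(=O)CCCCCCCCCCCCC)/C=C(C)\I | intermediate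
13 | (2Z,4R)-2,6-dimethyl-1-oxohepta-2,6-dien-4-yl tetradecanoate | C=C(C)C[C@@H](OC(=O)CCCCCCCCCCCCC)/C=C(C)\C=O | intermediate
14 | (1E,3Z,5R)-3,7-dimethyl-1-[(1-phenyl-1H-tetrazol-5-yl)sulfonyl]octa-1,3,7-trien-5-yl tetradecanoate | C=C(C)C[C@@H](OC(=O)CCCCCCCCCCCCC)/C=C(C)\C=C\S(=O)(=O)C1=NN=NN1c1ccccc1 | intermediate
15 | (1R,4R)-3,5,5-trimethyl-4-{[(1-phenyl-1H-tetrazol-5-yl)sulfonyl]methyl}cyclohex-2-en-1-yl tetradecanoate (1,4-trans) | O=S(=O)(C[C@H]1C(C)=C[C@H](OC(=O)CCCCCCCCCCCCC)CC1(C)C)C2=NN=NN2c3ccccc3 | intermediate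
16 | (4R,6R)-4-hydroxy-2,2,6-trimethylcyclohexan-1-one (actinol) | CC1(C)C[C@H](O)C[C@@H](C)C1=O | starting material
17 | hexadecanoyl chloride (palmitoyl chloride) | CCCCCCCCCCCCCCCC(=O)Cl | starting material
18 | (1R,5R)-3,3,5-trimethyl-4-oxocyclohexyl hexadecanoate | CC1(C)C[C@H](OC(=O)CCCCCCCCCCCCCCC)C[C@@H](C)C1=O | intermediate
19 | (1R)-3,5,5-trimethyl-4-{[(trifluoromethyl)sulfonyl]oxy}cyclohex-3-en-1-yl hexadecanoate | CC1=C(OS(=O)(=O)C(F)(F)F)C(C)(C)C[C@H](OC(=O)CCCCCCCCCCCCCCC)C1 | intermediate
20 | (1R)-4-formyl-3,5,5-trimethylcyclohex-3-en-1-yl hexadecanoate | CC1=C(C=O)C(C)(C)C[C@H](OC(=O)CCCCCCCCCCCCCCC)C1 | intermediate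
21 | (1R)-4-(hydroxymethyl)-3,5,5-trimethylcyclohex-3-en-1-yl hexadecanoate | CC1=C(CO)C(C)(C)C[C@H](OC(=O)CCCCCCCCCCCCCCC)C1 | intermediate
22 | {[(4R)-4-(hexadecanoyloxy)-2,6,6-trimethylcyclohex-1-en-1-yl]methyl}triphenylphosphonium bromide | CC1=C(C[P+](c2ccccc2)(c2ccccc2)c2ccccc2)C(C)(C)C[C@H](OC(=O)CCCCCCCCCCCCCCC)C1.[Br-] | intermediate
23 | crocetindial, (2E,4E,6E,8E,10E,12E,14E)-2,6,11,15-tetramethylhexadeca-2,4,6,8,10,12,14-heptaenedial | O=C/C(C)=C/C=C/C(C)=C/C=C/C=C(C)/C=C/C=C(C)/C=O | starting material
24 | {[(4R)-4-(hexadecanoyloxy)-2,6,6-trimethylcyclohex-1-en-1-yl]methylidene}triphenylphosphorane | CC1=C(C=P(c2ccccc2)(c2ccccc2)c2ccccc2)C(C)(C)C[C@H](OC(=O)CCCCCCCCCCCCCCC)C1 | intermediate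
25 | all-E (3R)-3-(hexadecanoyloxy)-8'-apo-β-caroten-8'-al | CCCCCCCCCCCCCCCC(=O)O[C@@H]1CC(C)=C(/C=C/C(C)=C/C=C/C(C)=C/C=C/C=C(C)/C=C/C=C(C)/C=O)C(C)(C)C1 | intermediate
26 | (7'Z)-isomer of 27 | CCCCCCCCCCCCCCCC(=O)O[C@@H]1CC(C)=C(/C=C/C(C)=C/C=C/C(C)=C/C=C/C=C(C)/C=C/C=C(C)/C=C\[C@H]2C(C)=C[C@H](OC(=O)CCCCCCCCCCCCC)CC2(C)C)C(C)(C)C1 | intermediate
27 | (3R,3'R,6'R)-β,ε-carotene-3,3'-diol 3-hexadecanoate 3'-tetradecanoate, all-E (lutein 3-palmitate 3'-myristate) | CCCCCCCCCCCCCCCC(=O)O[C@@H]1CC(C)=C(/C=C/C(C)=C/C=C/C(C)=C/C=C/C=C(C)/C=C/C=C(C)/C=C/[C@H]2C(C)=C[C@H](OC(=O)CCCCCCCCCCCCC)CC2(C)C)C(C)(C)C1 | target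

**Count**

Total steps: 15. Longest linear sequence: 7 steps (5 → 27 through steps 3–8 and 15; equally 16 → 27 through steps 9–15).

**Steps most likely to fail**

1. Step 8. The closure may show poor or reversed facial selectivity at C6'. The sulfonylvinyl arm can swing into the pseudo-axial sector to escape the C5' methyl group and the two methyl groups on the attacking carbon, which would make the 3',6'-cis ring the main product. Hydrogen-atom transfer to the electron-poor diene, giving reduction without cyclisation, is the second hazard.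
Fallback, from 10 back to 15: the closure is run in the mirror-image C3' series and C3' is corrected afterwards. Mitsunobu esterification of 10 with tetradecanoic acid (PPh3, DIAD) inverts the carbinol and gives (4S,5Z)-6-iodo-2-methylhepta-1,5-dien-4-yl tetradecanoate F1. The carbonylative formylation of step 6 then gives the (2Z,4S)-enal F2, and the olefination of step 7 with 4 gives the (1E,3Z,5S)-dienyl sulfone F3. The iron-hydride closure, now wanted in its cis sense, gives the (1S,4R)-cis sulfone ester F4, in which C6' already has the configuration of the target. DIBAL-H at −78 °C removes the acyl group to give the (1S,4R)-allylic alcohol F5, and a second Mitsunobu reaction with tetradecanoic acid inverts C3' and delivers 15.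

2. Step 15. Addition of the β-branched sulfonyl carbanion to the conjugated, α-methylated aldehyde may be slow and reversible, so that attack of the amide base on the two ester groups and decay of the metalated sulfone overtake the olefination.
Fallback, from 15 and 23 back to 27: the order of the two chain olefinations is exchanged. Sulfone 15 is joined under the same Julia–Kocienski conditions (with iodine equilibration) to crocetindial 23 in threefold excess, an ester-free partner whose excess can drive the reversible addition, to give all-E (3R,6R)-3-(tetradecanoyloxy)-8'-apo-ε-caroten-8'-al F6. Ylide 24, made from 22 as in step 14, then forms C7=C8 in a Wittig reaction, and the crude polyene, which holds some (7Z)-isomer of the target F7, is equilibrated with iodine to 27.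

3. Step 6. The (Z) geometry may be lost by isomerisation of the acylpalladium intermediate or of the enal toward the more stable E-enal, and palladium(0) may ionise the allylic myristate to a π-allyl complex that the tin hydride reduces.
Fallback, from 10 back to 14: palladium is avoided. Silylation of 10 (TBSCl, imidazole, DMF) gives the TBS ether F8. Iodine–lithium exchange (t-BuLi, Et2O, −78 °C) gives the (Z)-alkenyllithium F9, which DMF formylates to the (2Z,4R)-silyloxy enal F10. Olefination with 4 as in step 7 gives the silyloxy dienyl sulfone F11. HF·pyridine frees the (5R)-hydroxy dienyl sulfone F12, which is acylated at once with 11 (pyridine, −20 °C) to 14, before the hydroxyl can add to the vinyl sulfone.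

**Further compounds**

F1 | step 8 | (4S,5Z)-6-iodo-2-methylhepta-1,5-dien-4-yl tetradecanoate | C=C(C)C[C@H](OC(=O)CCCCCCCCCCCCC)/C=C(C)\I
F2 | step 8 | (2Z,4S)-2,6-dimethyl-1-oxohepta-2,6-dien-4-yl tetradecanoate | C=C(C)C[C@H](OC(=O)CCCCCCCCCCCCC)/C=C(C)\C=O
F3 | step 8 | (1E,3Z,5S)-3,7-dimethyl-1-[(1-phenyl-1H-tetrazol-5-yl)sulfonyl]octa-1,3,7-trien-5-yl tetradecanoate | C=C(C)C[C@H](OC(=O)CCCCCCCCCCCCC)/C=C(C)\C=C\S(=O)(=O)C1=NN=NN1c1ccccc1
F4 | step 8 | (1S,4R)-3,5,5-trimethyl-4-{[(1-phenyl-1H-tetrazol-5-yl)sulfonyl]methyl}cyclohex-2-en-1-yl tetradecanoate (1,4-cis) | O=S(=O)(C[C@H]1C(C)=C[C@@H](OC(=O)CCCCCCCCCCCCC)CC1(C)C)C2=NN=NN2c3ccccc3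
F5 | step 8 | (1S,4R)-3,5,5-trimethyl-4-{[(1-phenyl-1H-tetrazol-5-yl)sulfonyl]methyl}cyclohex-2-en-1-ol (1,4-cis) | O=S(=O)(C[C@H]1C(C)=C[C@@H](O)CC1(C)C)C2=NN=NN2c3ccccc3
F6 | step 15 | all-E (3R,6R)-3-(tetradecanoyloxy)-8'-apo-ε-caroten-8'-al | O=C/C(C)=C/C=C/C(C)=C/C=C/C=C(C)/C=C/C=C(C)/C=C/[C@H]1C(C)=C[C@H](OC(=O)CCCCCCCCCCCCC)CC1(C)C
F7 | step 15 | (7Z)-isomer of 27 | CCCCCCCCCCCCCCCC(=O)O[C@@H]1CC(C)=C(\C=C/C(C)=C/C=C/C(C)=C/C=C/C=C(C)/C=C/C=C(C)/C=C/[C@H]2C(C)=C[C@H](OC(=O)CCCCCCCCCCCCC)CC2(C)C)C(C)(C)C1
F8 | step 6 | tert-butyl{[(4R,5Z)-6-iodo-2-methylhepta-1,5-dien-4-yl]oxy}dimethylsilane | C=C(C)C[C@@H](O[Si](C)(C)C(C)(C)C)/C=C(C)\I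
F9 | step 6 | (2E,4R)-4-[(tert-butyldimethylsilyl)oxy]-6-methylhepta-2,6-dien-2-yllithium | C=C(C)C[C@@H](O[Si](C)(C)C(C)(C)C)/C=C(C)\[Li]
F10 | step 6 | (2Z,4R)-4-[(tert-butyldimethylsilyl)oxy]-2,6-dimethylhepta-2,6-dienal | C=C(C)C[C@@H](O[Si](C)(C)C(C)(C)C)/C=C(C)\C=O
F11 | step 6 | 5-({(1E,3Z,5R)-5-[(tert-butyldimethylsilyl)oxy]-3,7-dimethylocta-1,3,7-trien-1-yl}sulfonyl)-1-phenyl-1H-tetrazole | C=C(C)C[C@@H](O[Si](C)(C)C(C)(C)C)/C=C(C)\C=C\S(=O)(=O)C1=NN=NN1c1ccccc1
F12 | step 6 | (1E,3Z,5R)-3,7-dimethyl-1-[(1-phenyl-1H-tetrazol-5-yl)sulfonyl]octa-1,3,7-trien-5-ol | C=C(C)C[C@@H](O)/C=C(C)\C=C\S(=O)(=O)C1=NN=NN1c1ccccc1
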